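The numbers of this flask were chosen freely.

Since E is charged at 1.50 equiv on D, the easy first step is to name D the limiting reagent and keep my ledger in D.

| setting | Thursday's | Wednesday's | Tuesday's |
|---|---|---|---|
| D | 28 mM | 28 mM | 28 mM |
| E | 1.50 equiv | 1.50 equiv | 1.50 equiv |
| temperature | 25 °C | 45 °C | 65 °C |
| time | 2.0 min | 2.0 min | 2.0 min |

    Z ⇌ J (K1 = 0.651, k1 = 2.79 × 10⁻⁴ s⁻¹, Ea1 = 94.0 kJ mol⁻¹, ΔH1 = 5.00 kJ mol⁻¹)
    D.G → Z (k2 = 0.00555 s⁻¹, Ea2 = 75.0 kJ mol⁻¹)
    D + D.G → D.D.G (k3 = 0.0260 M⁻¹ s⁻¹, Ea3 = 52.0 kJ mol⁻¹)
    G ⇌ Q (K4 = 11.5, k4 = 0.00123 s⁻¹, Ea4 = 88.0 kJ mol⁻¹, ΔH4 = 8.00 kJ mol⁻¹)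
    D + G → D.G (k5 = 0.195 M⁻¹ s⁻¹, Ea5 = 42.0 kJ mol⁻¹)
    E ⇌ G, rate k6*(cs6 - [G]) while solid is left; crystals form when [G] > cs6 (cs6 = 22 mM, k6 = 0.00506 s⁻¹)
    (constants at 25 °C)

- in percentages every species weighs as the D in it: one D.D.G counts as two
- as a solid, counted per litre of solution: E
- the list of constants is for 25 °C, to be carried to other temperatures by the activation energies and enthalpies
- at the start none of E is in solution

- which of these there is most of at the end, counted by the D in it, Thursday's (D.G / D.D.G / J / Z / D)
- which of these there is most of at the end, counted by the D in it, Wednesday's (D.G / D.D.G / J / Z / D)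
- which of these there is most of at the end, counted by the D in it, Tuesday's (D.G / D.D.G / J / Z / D)
- final amount of the leader among these, as a percentage of the D charged, in Thursday's
- final amount of the leader among these, as a percentage of the D charged, in Wednesday's
- final amount of the leader among these, as a percentage of the D charged, in Tuesday's

The first entry is the feed. Solid E gives G at its coefficient 0.00506 s⁻¹ times the gap below the solubility 22 mM, so with no G yet present the feed is g = 6.68 mM min⁻¹, and it can only slow down from there. The constants give this feed no activation energy, so over 2.0 min it delivers at most 13.4 mM of G in Thursday's, Wednesday's and Tuesday's alike, which is 47.7% of the 28 mM of D. Counting one D per G would leave D with 52.3%, but this is an estimate and no floor, since D + D.G → D.D.G takes a second D with no new G, and D.D.G counts as two. At 25 °C, with D at its charge, the ring closes faster than a second D takes D.G, and the ring closure has the larger activation energy, so I treat the second D as a small correction and commit to D as the leader in each of them.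

For Thursday's I can go further. While D stays near its charge, G is pseudo-first-order, and three terms pull it back. D + G runs at 0.328 min⁻¹, which by itself gives G a half-life of 2.1 min. G to Q runs at 0.074 min⁻¹, and the slowing of the feed counts 0.3 min⁻¹. At 25 °C D therefore takes G faster than Q does, but heating narrows that gap, because the activation energy of G to Q is larger. I leave out the return of Q to G. The three terms sum to κ = 0.705 min⁻¹, so G climbs exponentially toward the plateau g/κ = 9.47 mM. Its climb costs a lag, one minus exp(−κt), divided by κ, which is 1.07 min here. Multiplying the rate constant 0.195 M⁻¹ s⁻¹ by the plateau and by the time less the lag gives 10.3% for Thursday's. This is the drawn share, the part of the charged D that has passed through D + G by time t.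

The books then close quickly. D.G goes to Z with a half-life of 2.08 min, longer than the run, so I expect most of the drawn D to be still sitting as D.G. A second D takes D.G 7.62 times more slowly than the ring closes, so D.D.G is a small entry. Thursday's ends, by my reckoning, with 89.7% of D; for the warmer flasks I commit to the leader and no figure.

The forecast names D for Thursday's, D for Wednesday's and D for Tuesday's, at 90%, 82% and 83.5%, and holds that heating “also diverts G to Q much faster”.

The leader is D at 89.9% in Thursday's, D at 82.8% in Wednesday's and D at 84.2% in Tuesday's. In Tuesday's, Q stands at 7.33 mM after 2.00 min, more than the 4.42 mM of D gone from the charge. Thursday's has lost 10.1% of its D against a drawn share of 10.3%. Taken at 50 s, the same drawn share for Thursday's comes to 2.25%, which puts D at 97.8%, and the early reading holds 97.7%.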